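**Retrosynthetic overview**

1. Locants used here: ring C1 (CH carrying the side chain), C2 (CH2), C3 and C4 (oxirane CH and C–CH3), C5 and C6 (the two CH–O-angeloyl carbons, C5 next to C4); side chain C7 (C=CH2) and C8 (CH–OAc).
2. Enabling feature: C5–O next to the C4(CH3)–C3 oxirane is a latent 2-methylcyclohex-2-en-1-one (C5=O, C4=C3). That enone is a propyne unit (C3≡C4–CH3) inserted into the acyl–CH2 bond C5–C2 of a 3-substituted cyclobutanone (C5, C6, C1, C2), whose mirror plane through C5 and C1 makes C1 prochiral.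
3. Key disconnection: C2–C3 and C4–C5 together, by an enantiotopic-bond-selective, nickel-catalysed alkyne insertion into the cyclobutanone (strain-release formal [4+2]); the cyclobutanone comes from a ketene–alkene [2+2].
4. After it: C6 bromination (trans), reduction and closure to a C5–C6 oxirane cis to the side chain, anti opening at allylic C5 by angelic acid, C6–OH-directed epoxidation of C3=C4, second angeloylation; then the side chain: acetal → aldehyde → α-methylenation (C7) → asymmetric allylboration (C8) → acetate → cross-metathesis (prenyl end).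
5. Order of ring formation: cyclobutanone (step 2) → six-membered carbocycle (step 4) → transient C5–C6 oxirane (step 7) → C3–C4 oxirane (step 9).

Key step: step 4

Remark: all compounds marked "starting material" in the list are taken as commercial; in step 4, whichever ligand enantiomer gives the drawn configuration is meant; the sense of induction of every other chiral catalyst is assigned by analogy with simple substrates, and the catalyst antipode would be used if it proved opposite.

**Route**

Step 1
Reactants: 1 prop-1-yn-1-ylmagnesium bromide; 2 benzylchlorodimethylsilane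
Product: 3 benzyldimethyl(prop-1-yn-1-yl)silane
Conditions: THF, 0 °C → rt
Reagents that add atoms: none
Why: Silylation of an alkynyl Grignard reagent (nucleophilic substitution at silicon) should give the internal silylalkyne, whose benzyldimethylsilyl group later steers regiochemistry and is removable with fluoride.

Step 2
Reactants: 4 4,4-diethoxybut-1-ene; 5 trichloroacetyl chloride
Product: 7 rac-2,2-dichloro-3-(2,2-diethoxyethyl)cyclobutan-1-one, via dichloroketene 6 (not isolated)
Conditions: Zn–Cu couple, POCl3, Et2O, 35 °C, slow addition of 5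
Reagents that add atoms: none
Why: Thermal ketene–alkene [2+2] cycloaddition of dichloroketene made in situ by zinc dechlorination should join the carbonyl carbon to the terminal CH2 of the alkene, placing the substituent at C3 of the cyclobutanone; the one stereocentre formed is racemic and disappears in step 3.

Step 3
Reactants: 7 rac-2,2-dichloro-3-(2,2-diethoxyethyl)cyclobutan-1-one
Product: 9 3-(2,2-diethoxyethyl)cyclobutan-1-one, via monochlorocyclobutanone 8 (not isolated)
Conditions: Zn dust, NH4Cl, EtOH, rt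
Reagents that add atoms: none
Why: Zinc-mediated reductive dechlorination of the α,α-dichloroketone under buffered conditions should remove both chlorines and leave the achiral, mirror-symmetric cyclobutanone with the acetal intact.

Step 4
Reactants: 9 3-(2,2-diethoxyethyl)cyclobutan-1-one; 3 benzyldimethyl(prop-1-yn-1-yl)silane
Product: 10 (5S)-3-[benzyl(dimethyl)silyl]-5-(2,2-diethoxyethyl)-2-methylcyclohex-2-en-1-one
Conditions: Ni(cod)2 (10 mol%), BINOL-derived N,N-bis(1-phenylethyl)phosphoramidite (20 mol%; diastereomer with the axis unlike both benzylic centres, enantiomer chosen for the configuration of 10), toluene, 90 °C, slow addition of 3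
Reagents that add atoms: none
Why: Proposed new method: zerovalent nickel should couple the ketone carbonyl of 9 and alkyne 3 oxidatively to an oxanickelacyclopentene (C4–C5 bond, with the silyl-bearing carbon on nickel as in nickel-mediated carbonyl–silylalkyne couplings), then β-carbon elimination cleaves one acyl–CH2 bond of the spiro four-membered ring with release of its strain, and C(sp3)–C(sp2) reductive elimination from the seven-membered nickelacycle forms C2–C3 and frees the catalyst. The closest known reaction types are the nickel/phosphine-catalysed intermolecular insertion of internal alkynes into cyclobutanones (racemic formal [4+2]) and the nickel/chiral-phosphoramidite-catalysed enantioselective intramolecular alkene insertion into prochiral cyclobutanones; new here is their combination in an intermolecular, enantiotopic-bond-selective form. The six-membered ring is closed by two-carbon ring expansion, its last bond arising by reductive elimination, not by cyclisation of a chain. The only stereocentre, C1, is not a reacting atom; it becomes stereogenic because the ligand-bound nickel selects one of the two enantiotopic C5–CH2 bonds related by the mirror plane through C5 and C1, so the phosphoramidite controls its configuration. The step needs regioselectivity (methyl on C4 next to the carbonyl), secured by the silyl group that prefers the nickel-bound carbon and is removed in step 5, and chemoselectivity over alkyne oligomerisation, secured by the internal silyl-capped alkyne and its slow addition; the acetal is a spectator.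

Step 5
Reactants: 10 (5S)-3-[benzyl(dimethyl)silyl]-5-(2,2-diethoxyethyl)-2-methylcyclohex-2-en-1-one
Product: 11 (5S)-5-(2,2-diethoxyethyl)-2-methylcyclohex-2-en-1-one
Conditions: Bu4NF, THF, 0 °C → rt
Reagents that add atoms: none
Why: Fluoride-induced protodesilylation of the alkenyl benzyldimethylsilane (attack at silicon, protonation at C3) should remove the directing silyl group without touching C1.

Step 6
Reactants: 11 (5S)-5-(2,2-diethoxyethyl)-2-methylcyclohex-2-en-1-one
Product: 14 (5S,6S)-6-bromo-5-(2,2-diethoxyethyl)-2-methylcyclohex-2-en-1-one, via lithium dienolate 12 (not isolated), via trimethylsilyl dienol ether 13 (not isolated)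
Conditions: LiN(iPr)2, THF, −78 °C; Me3SiCl; then N-bromosuccinimide, THF, −78 → 0 °C
Reagents that add atoms: N-bromosuccinimide, O=C1CCC(=O)N1Br
Why: Kinetic α'-deprotonation to the cross-conjugated dienolate, silylation and electrophilic α-bromination of the silyl dienol ether should place bromine at C6 on the face opposite the neighbouring C1 substituent (trans).

Step 7
Reactants: 14 (5S,6S)-6-bromo-5-(2,2-diethoxyethyl)-2-methylcyclohex-2-en-1-one
Product: 16 (1S,5S,6R)-5-(2,2-diethoxyethyl)-2-methyl-7-oxabicyclo[4.1.0]hept-2-ene, via trans-bromohydrin 15 (not isolated)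
Conditions: (S)-2-methyl-CBS-oxazaborolidine (0.2 equiv), catecholborane, toluene, −78 °C; aqueous work-up; then K2CO3, EtOH, rt
Reagents that add atoms: none
Why: Corey–Bakshi–Shibata reduction (alkenyl branch as the large group, reinforced by axial hydride delivery to the conformer with equatorial bromine) should give the C5 alcohol trans to bromine, and intramolecular Williamson displacement (SN2, inversion at C6) should then close the oxirane on the face of the C1 side chain.

Step 8
Reactants: 16 (1S,5S,6R)-5-(2,2-diethoxyethyl)-2-methyl-7-oxabicyclo[4.1.0]hept-2-ene; 17 angelic acid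
Product: 18 (1R,5S,6R)-5-(2,2-diethoxyethyl)-6-hydroxy-2-methylcyclohex-2-en-1-yl (2Z)-2-methylbut-2-enoate
Conditions: 17 (3 equiv), Cs2CO3 (0.1 equiv), MeCN, 40 °C
Reagents that add atoms: none
Why: Acid-assisted SN2 opening of the vinyl oxirane at the activated allylic carbon C5 (anti, trans-diaxial) should install the C5 angelate with inversion and leave the C6 hydroxyl cis to the side chain.

Step 9
Reactants: 18 (1R,5S,6R)-5-(2,2-diethoxyethyl)-6-hydroxy-2-methylcyclohex-2-en-1-yl (2Z)-2-methylbut-2-enoate
Product: 19 (1S,2S,3R,4S,6S)-4-(2,2-diethoxyethyl)-3-hydroxy-1-methyl-7-oxabicyclo[4.1.0]heptan-2-yl (2Z)-2-methylbut-2-enoate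
Conditions: VO(acac)2 (5 mol%), tert-butyl hydroperoxide (decane), CH2Cl2, 0 °C → rt
Reagents that add atoms: tert-butyl hydroperoxide, CC(C)(C)OO
Why: Hydroxyl-directed vanadium-catalysed epoxidation by the axial homoallylic C6–OH should deliver oxygen to the C3=C4 face syn to C6–OH and anti to the allylic angelate, setting C3 and C4, while the electron-poor angelate alkene stays untouched.

Step 10
Reactants: 19 (1S,2S,3R,4S,6S)-4-(2,2-diethoxyethyl)-3-hydroxy-1-methyl-7-oxabicyclo[4.1.0]heptan-2-yl (2Z)-2-methylbut-2-enoate; 17 angelic acid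
Product: 21 (1S,2S,3R,4S,6S)-4-(2,2-diethoxyethyl)-1-methyl-7-oxabicyclo[4.1.0]heptane-2,3-diyl bis[(2Z)-2-methylbut-2-enoate], via mixed anhydride 20 (not isolated)
Conditions: 17, 2,4,6-trichlorobenzoyl chloride, Et3N, toluene, rt; then 19, 75 °C
Reagents that add atoms: none
Why: Yamaguchi-type esterification through the mixed anhydride without a nucleophilic pyridine catalyst should acylate C6–OH while avoiding Z-to-E isomerisation of the angeloyl unit; no stereocentre is affected.

Step 11
Reactants: 21 (1S,2S,3R,4S,6S)-4-(2,2-diethoxyethyl)-1-methyl-7-oxabicyclo[4.1.0]heptane-2,3-diyl bis[(2Z)-2-methylbut-2-enoate]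
Product: 22 (1S,2S,3R,4S,6S)-1-methyl-4-(2-oxoethyl)-7-oxabicyclo[4.1.0]heptane-2,3-diyl bis[(2Z)-2-methylbut-2-enoate]
Conditions: pyridinium p-toluenesulfonate (0.2 equiv), acetone/H2O 9:1, 40 °C
Reagents that add atoms: water, O
Why: Mild acid-catalysed hydrolysis of the acyclic diethyl acetal should unmask the aldehyde under conditions that the ester-flanked trisubstituted oxirane tolerates.

Step 12
Reactants: 22 (1S,2S,3R,4S,6S)-1-methyl-4-(2-oxoethyl)-7-oxabicyclo[4.1.0]heptane-2,3-diyl bis[(2Z)-2-methylbut-2-enoate]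
Product: 23 (1S,2S,3R,4S,6S)-1-methyl-4-(3-oxoprop-1-en-2-yl)-7-oxabicyclo[4.1.0]heptane-2,3-diyl bis[(2Z)-2-methylbut-2-enoate]
Conditions: aqueous formaldehyde (37%), pyrrolidine (10 mol%), propionic acid (10 mol%), iPrOH, 45 °C
Reagents that add atoms: formaldehyde, C=O
Why: Organocatalytic α-methylenation of the aldehyde (enamine Mannich addition followed by amine elimination) should install the C7 exo-methylene; C1 stays configurationally intact under the weakly basic catalytic conditions.

Step 13
Reactants: 23 (1S,2S,3R,4S,6S)-1-methyl-4-(3-oxoprop-1-en-2-yl)-7-oxabicyclo[4.1.0]heptane-2,3-diyl bis[(2Z)-2-methylbut-2-enoate]; 24 2-allyl-4,4,5,5-tetramethyl-1,3,2-dioxaborolane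
Product: 26 (1S,2S,3R,4S,6S)-4-[(3S)-3-hydroxyhexa-1,5-dien-2-yl]-1-methyl-7-oxabicyclo[4.1.0]heptane-2,3-diyl bis[(2Z)-2-methylbut-2-enoate], via O-boronate 25 (not isolated)
Conditions: (S)-TRIP [(S)-3,3'-bis(2,4,6-triisopropylphenyl)-1,1'-binaphthyl-2,2'-diyl hydrogen phosphate] (5 mol%), toluene, −30 °C; aqueous work-up
Reagents that add atoms: none
Why: Chiral phosphoric acid-catalysed allylboration through a closed chair transition state should deliver allyl to the Si face of the enal and set C8 as (S) under catalyst control, chemoselectively at the aldehyde in the presence of esters and oxirane.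

Step 14
Reactants: 26 (1S,2S,3R,4S,6S)-4-[(3S)-3-hydroxyhexa-1,5-dien-2-yl]-1-methyl-7-oxabicyclo[4.1.0]heptane-2,3-diyl bis[(2Z)-2-methylbut-2-enoate]
Product: 27 (1S,2S,3R,4S,6S)-4-[(3S)-3-acetoxyhexa-1,5-dien-2-yl]-1-methyl-7-oxabicyclo[4.1.0]heptane-2,3-diyl bis[(2Z)-2-methylbut-2-enoate]
Conditions: Ac2O, pyridine, 4-(dimethylamino)pyridine (cat.), CH2Cl2, 0 °C → rt
Reagents that add atoms: acetic anhydride, CC(=O)OC(C)=O
Why: Standard nucleophile-catalysed O-acetylation of the secondary allylic alcohol proceeds with retention at C8.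

Step 15
Reactants: 27 (1S,2S,3R,4S,6S)-4-[(3S)-3-acetoxyhexa-1,5-dien-2-yl]-1-methyl-7-oxabicyclo[4.1.0]heptane-2,3-diyl bis[(2Z)-2-methylbut-2-enoate]; 28 2-methylbut-2-ene
Product: 29 CNP0188566.1, (1S,2S,3R,4S,6S)-4-[(3S)-3-acetoxy-6-methylhepta-1,5-dien-2-yl]-1-methyl-7-oxabicyclo[4.1.0]heptane-2,3-diyl bis[(2Z)-2-methylbut-2-enoate]
Conditions: second-generation Grubbs catalyst (H2IMes)(PCy3)Cl2Ru=CHPh (5 mol%), 28 as co-solvent, CH2Cl2, 40 °C
Reagents that add atoms: none
Why: Olefin cross-metathesis of the only monosubstituted alkene with 2-methylbut-2-ene should build the prenyl terminus, since the 1,1-disubstituted C7 methylene and the electron-poor trisubstituted angelate alkenes are unreactive partners.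

**Compound list**

1 | prop-1-yn-1-ylmagnesium bromide | CC#C[Mg]Br | starting material
2 | benzylchlorodimethylsilane | C[Si](C)(Cl)Cc1ccccc1 | starting material
3 | benzyldimethyl(prop-1-yn-1-yl)silane | CC#C[Si](C)(C)Cc1ccccc1 | intermediate
4 | 4,4-diethoxybut-1-ene | C=CCC(OCC)OCC | starting material
5 | trichloroacetyl chloride | ClC(Cl)(Cl)C(Cl)=O | starting material
6 | dichloroketene | ClC(Cl)=C=O | intermediate
7 | rac-2,2-dichloro-3-(2,2-diethoxyethyl)cyclobutan-1-one | CCOC(OCC)CC1CC(=O)C1(Cl)Cl | intermediate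
8 | 2-chloro-3-(2,2-diethoxyethyl)cyclobutan-1-one (stereoisomer mixture) | CCOC(OCC)CC1CC(=O)C1Cl | intermediate
9 | 3-(2,2-diethoxyethyl)cyclobutan-1-one (achiral) | CCOC(OCC)CC1CC(=O)C1 | intermediate
10 | (5S)-3-[benzyl(dimethyl)silyl]-5-(2,2-diethoxyethyl)-2-methylcyclohex-2-en-1-one | CCOC(OCC)C[C@@H]1CC([Si](C)(C)Cc2ccccc2)=C(C)C(=O)C1 | intermediate
11 | (5S)-5-(2,2-diethoxyethyl)-2-methylcyclohex-2-en-1-one | CCOC(OCC)C[C@@H]1CC=C(C)C(=O)C1 | intermediate
12 | lithium cross-conjugated dienolate of 11 (O–Li on C5, C5=C6) | CCOC(OCC)C[C@@H]1CC=C(C)C([O-])=C1.[Li+] | intermediate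
13 | trimethylsilyl dienol ether of 11 (OSiMe3 on C5, C5=C6) | CCOC(OCC)C[C@@H]1CC=C(C)C(O[Si](C)(C)C)=C1 | intermediate
14 | (5S,6S)-6-bromo-5-(2,2-diethoxyethyl)-2-methylcyclohex-2-en-1-one (Br trans to side chain) | CCOC(OCC)C[C@@H]1CC=C(C)C(=O)[C@H]1Br | intermediate
15 | (1S,5S,6S)-6-bromo-5-(2,2-diethoxyethyl)-2-methylcyclohex-2-en-1-ol (OH trans to Br) | CCOC(OCC)C[C@@H]1CC=C(C)[C@H](O)[C@H]1Br | intermediate
16 | (1S,5S,6R)-5-(2,2-diethoxyethyl)-2-methyl-7-oxabicyclo[4.1.0]hept-2-ene (oxirane cis to side chain) | CCOC(OCC)C[C@@H]1CC=C(C)[C@@H]2O[C@H]12 | intermediate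
17 | angelic acid, (2Z)-2-methylbut-2-enoic acid | OC(=O)/C(C)=C\C | starting material
18 | (1R,5S,6R)-5-(2,2-diethoxyethyl)-6-hydroxy-2-methylcyclohex-2-en-1-yl (2Z)-2-methylbut-2-enoate | CCOC(OCC)C[C@@H]1CC=C(C)[C@@H](OC(=O)/C(C)=C\C)[C@@H]1O | intermediate
19 | (1S,2S,3R,4S,6S)-4-(2,2-diethoxyethyl)-3-hydroxy-1-methyl-7-oxabicyclo[4.1.0]heptan-2-yl (2Z)-2-methylbut-2-enoate | CCOC(OCC)C[C@@H]1C[C@@H]2O[C@]2(C)[C@@H](OC(=O)/C(C)=C\C)[C@@H]1O | intermediate
20 | (2Z)-2-methylbut-2-enoic 2,4,6-trichlorobenzoic anhydride | O=C(OC(=O)c1c(Cl)cc(Cl)cc1Cl)/C(C)=C\C | intermediate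
21 | (1S,2S,3R,4S,6S)-4-(2,2-diethoxyethyl)-1-methyl-7-oxabicyclo[4.1.0]heptane-2,3-diyl bis[(2Z)-2-methylbut-2-enoate] | CCOC(OCC)C[C@@H]1C[C@@H]2O[C@]2(C)[C@@H](OC(=O)/C(C)=C\C)[C@@H]1OC(=O)/C(C)=C\C | intermediate
22 | (1S,2S,3R,4S,6S)-1-methyl-4-(2-oxoethyl)-7-oxabicyclo[4.1.0]heptane-2,3-diyl bis[(2Z)-2-methylbut-2-enoate] | O=CC[C@@H]1C[C@@H]2O[C@]2(C)[C@@H](OC(=O)/C(C)=C\C)[C@@H]1OC(=O)/C(C)=C\C | intermediate
23 | (1S,2S,3R,4S,6S)-1-methyl-4-(3-oxoprop-1-en-2-yl)-7-oxabicyclo[4.1.0]heptane-2,3-diyl bis[(2Z)-2-methylbut-2-enoate] | C=C(C=O)[C@@H]1C[C@@H]2O[C@]2(C)[C@@H](OC(=O)/C(C)=C\C)[C@@H]1OC(=O)/C(C)=C\C | intermediate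
24 | 2-allyl-4,4,5,5-tetramethyl-1,3,2-dioxaborolane | C=CCB1OC(C)(C)C(C)(C)O1 | starting material
25 | O-pinacolboronate of 26 | C=C([C@H](CC=C)OB1OC(C)(C)C(C)(C)O1)[C@@H]1C[C@@H]2O[C@]2(C)[C@@H](OC(=O)/C(C)=C\C)[C@@H]1OC(=O)/C(C)=C\C | intermediate
26 | (1S,2S,3R,4S,6S)-4-[(3S)-3-hydroxyhexa-1,5-dien-2-yl]-1-methyl-7-oxabicyclo[4.1.0]heptane-2,3-diyl bis[(2Z)-2-methylbut-2-enoate] | C=C([C@H](CC=C)O)[C@@H]1C[C@@H]2O[C@]2(C)[C@@H](OC(=O)/C(C)=C\C)[C@@H]1OC(=O)/C(C)=C\C | intermediate
27 | (1S,2S,3R,4S,6S)-4-[(3S)-3-acetoxyhexa-1,5-dien-2-yl]-1-methyl-7-oxabicyclo[4.1.0]heptane-2,3-diyl bis[(2Z)-2-methylbut-2-enoate] | C=C([C@H](CC=C)OC(C)=O)[C@@H]1C[C@@H]2O[C@]2(C)[C@@H](OC(=O)/C(C)=C\C)[C@@H]1OC(=O)/C(C)=C\C | intermediate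
28 | 2-methylbut-2-ene | CC=C(C)C | starting material
29 | CNP0188566.1, (1S,2S,3R,4S,6S)-4-[(3S)-3-acetoxy-6-methylhepta-1,5-dien-2-yl]-1-methyl-7-oxabicyclo[4.1.0]heptane-2,3-diyl bis[(2Z)-2-methylbut-2-enoate] | C=C([C@H](CC=C(C)C)OC(C)=O)[C@@H]1C[C@@H]2O[C@]2(C)[C@@H](OC(=O)/C(C)=C\C)[C@@H]1OC(=O)/C(C)=C\C | target

**Count and risks**

Total step count: 15. Longest linear sequence: 14 steps (4 → 29, steps 2–15); step 1 is a one-step branch.

Steps most likely to fail:

Step 4 (Proposed new method). What may go wrong: too little discrimination between the two enantiotopic acyl–CH2 bonds, or alkyne oligomerisation outrunning insertion with the chiral ligand. Fallback by known chemistry, setting out from 9 (with 3) and coming back at 11: the established achiral insertion (Ni(cod)2, PCy3, toluene, 100 °C) should give the racemic silyl enone F1; Bu4NF then gives the racemic enone F2; NaBH4 with CeCl3·7H2O in EtOH gives the racemic cis-allylic alcohol F3. Lipase-mediated kinetic resolution (Candida antarctica lipase B, vinyl acetate, hexane) should acetylate the enantiomer of the required series (alkenyl branch large, ring CH2 medium) to the acetate F4. F4 is separated from the unreacted antipode, methanolysed (K2CO3, MeOH) to the alcohol F5 and oxidised with MnO2 to 11.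

Step 8. What may go wrong: conjugate (1,4) opening of the vinyl oxirane, acyl migration between O5 and O6 (which would misdirect step 9), or Z-to-E isomerisation on prolonged heating. Fallback, setting out from 14 and coming back at 21 (it also by-passes steps 7, 9 and 10): displacement of bromide by caesium angelate (from 17 and Cs2CO3, DMF, rt; SN2 at the α-keto carbon with inversion) should give the cis-acyloxy enone F6. Reduction with NaBH4 and CeCl3·7H2O, anti to the axial acyloxy group, should give the all-cis hydroxy ester F7. Mitsunobu esterification with 17 (PPh3, diisopropyl azodicarboxylate, toluene; inversion at allylic C5) should give the bis-angelate cyclohexene F8. Epoxidation with 3-chloroperbenzoic acid anti to the allylic ester then gives 21.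

Step 10. What may go wrong: sluggish acylation of the hindered axial C6 hydroxyl, with isomerisation of the activated angeloyl donor or acyl migration and oxirane opening at the temperature needed. Fallback, setting out from 19 and coming back at 21: esterification of 19 with 2-[bis(2,2,2-trifluoroethoxy)phosphoryl]propanoic acid (N,N'-dicyclohexylcarbodiimide, 4-(dimethylamino)pyridine, CH2Cl2) should give the phosphonate ester F9. Still–Gennari olefination of F9 with acetaldehyde (KN(SiMe3)2, 18-crown-6, THF, −78 °C) then builds the Z-configured 2-methylbut-2-enoate on the molecule and gives 21.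

Further compounds
F1 | step 4 | racemic 3-[benzyl(dimethyl)silyl]-5-(2,2-diethoxyethyl)-2-methylcyclohex-2-en-1-one | CCOC(OCC)CC1CC([Si](C)(C)Cc2ccccc2)=C(C)C(=O)C1
F2 | step 4 | racemic 5-(2,2-diethoxyethyl)-2-methylcyclohex-2-en-1-one | CCOC(OCC)CC1CC=C(C)C(=O)C1
F3 | step 4 | racemic cis-5-(2,2-diethoxyethyl)-2-methylcyclohex-2-en-1-ol | CCOC(OCC)CC1CC=C(C)C(O)C1
F4 | step 4 | (1R,5R)-5-(2,2-diethoxyethyl)-2-methylcyclohex-2-en-1-yl acetate | CCOC(OCC)C[C@@H]1CC=C(C)[C@H](OC(C)=O)C1
F5 | step 4 | (1R,5R)-5-(2,2-diethoxyethyl)-2-methylcyclohex-2-en-1-ol | CCOC(OCC)C[C@@H]1CC=C(C)[C@H](O)C1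
F6 | step 8 | (1R,6S)-6-(2,2-diethoxyethyl)-3-methyl-2-oxocyclohex-3-en-1-yl (2Z)-2-methylbut-2-enoate | CCOC(OCC)C[C@@H]1CC=C(C)C(=O)[C@@H]1OC(=O)/C(C)=C\C
F7 | step 8 | (1R,2S,6S)-6-(2,2-diethoxyethyl)-2-hydroxy-3-methylcyclohex-3-en-1-yl (2Z)-2-methylbut-2-enoate | CCOC(OCC)C[C@@H]1CC=C(C)[C@H](O)[C@@H]1OC(=O)/C(C)=C\C
F8 | step 8 | (1R,2R,6S)-6-(2,2-diethoxyethyl)-3-methylcyclohex-3-ene-1,2-diyl bis[(2Z)-2-methylbut-2-enoate] | CCOC(OCC)C[C@@H]1CC=C(C)[C@@H](OC(=O)/C(C)=C\C)[C@@H]1OC(=O)/C(C)=C\C
F9 | step 10 | 2-[bis(2,2,2-trifluoroethoxy)phosphoryl]propanoate of 19 at the C6 oxygen (mixture at the phosphonate α-carbon) | CCOC(OCC)C[C@@H]1C[C@@H]2O[C@]2(C)[C@@H](OC(=O)/C(C)=C\C)[C@@H]1OC(=O)C(C)P(=O)(OCC(F)(F)F)OCC(F)(F)F
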